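The route uses cembrane numbering, with C1 as the isopropylidene-bearing ring carbon. The array O–C9=C10–C11–C12(Me)–OAc is shared by the oxolane and the 14-membered carbocycle. It is a homoallylic acetate, and so the opened form of a C9 cyclopropylcarbinyl cation whose C10–C11–C12 ring is geraniol's allylic alkene plus one methylene. The precursor is therefore a 13-membered carbocycle fused to that cyclopropane. It bears the C9 ketone, a C6 triethylsilyl ether and the finished C1–C4 dienone. One operation closes the oxolane (O6–C9), ionises to the oxocarbenium ion and lets acetate cleave C10–C12 at C12 with inversion. This delivers the 14-membered ring, the Z enol ether and the tertiary acetate. Nucleophilic epoxidation of C3=C4 ends the route.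

Key step: step 17

Remark 1: the C1 centre made in step 4 and the C2 carbinol made in step 15 are carried as epimer mixtures, because steps 14 and 16 erase them. Their SMILES leave these centres open.
Remark 2: the macrocyclic precursor is a hydroxy diketone (carbonyls at C2 and C9). It is used as its C6 silyl ether, since a free hydroxyl could be acylated irreversibly or would set acid free in the key step.
Remark 3: the sense of induction assigned to each chiral reagent follows the behaviour of the simple parent substrates of that method.

Step 1
Reactants: 1 geraniol; 2 diiodomethane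
Product: 3 [(1S,2S)-2-methyl-2-(4-methylpent-3-en-1-yl)cyclopropyl]methanol
Conditions: Et2Zn, DME, CH2Cl2, −10 °C; (4R,5R)-2-butyl-N,N,N′,N′-tetramethyl-1,3,2-dioxaborolane-4,5-dicarboxamide (1.2 equiv), −10 °C → rt
Reagents that add atoms: none
Why: Charette asymmetric Simmons–Smith cyclopropanation, in which the zinc alkoxide of 1 binds the (R,R)-dioxaborolane and methylene is delivered to the face that gives (S,S) products from E-allylic alcohols, so that C10 and C12 are set together, the E geometry places the methyl group cis to CH2OH, and the remote trisubstituted alkene, which has no directing group, is left alone.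

Step 2
Reactants: 3 cyclopropylmethanol
Product: 4 (1S,2S)-2-methyl-2-(4-methylpent-3-en-1-yl)cyclopropane-1-carboxylic acid
Conditions: TEMPO (0.2 equiv), PhI(OAc)2 (2.2 equiv), MeCN/H2O 1:1, rt
Reagents that add atoms: water, O
Why: Oxoammonium (TEMPO/PhI(OAc)2) oxidation takes the primary alcohol through the aldehyde hydrate to the acid without an oxidant that attacks the trisubstituted alkene and without touching the cyclopropane centres.

Step 3
Reactants: 4 cyclopropanecarboxylic acid
Product: 5 (1S,2S)-N-methoxy-N,2-dimethyl-2-(4-methylpent-3-en-1-yl)cyclopropane-1-carboxamide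
Conditions: MeNH(OMe)·HCl, EDCI·HCl, N-methylmorpholine, CH2Cl2, 0 °C → rt
Reagents that add atoms: N,O-dimethylhydroxylamine hydrochloride, CNOC.Cl
Why: Carbodiimide amide coupling gives the Weinreb amide, chosen because it is the weakest acceptor that C9 can carry through the Lewis acid of step 4 and still becomes a ketone in one step.

Step 4
Reactants: 5 Weinreb amide; 6 formaldehyde (as paraformaldehyde)
Product: 7 (1S,2S)-2-[3-(hydroxymethyl)-4-methylpent-4-en-1-yl]-N-methoxy-N,2-dimethylcyclopropane-1-carboxamide (both C1 epimers)
Conditions: Me2AlCl (3 equiv), CH2Cl2, −78 → 0 °C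
Reagents that add atoms: none
Why: Lewis-acid-promoted carbonyl-ene reaction in which the formaldehyde–Me2AlCl complex attacks the less substituted alkene carbon (future C1) and takes hydrogen from a geminal methyl group, adding C2 as CH2OH and leaving an isopropenyl group, while Me2AlCl removes protons as methane, the amide-substituted cyclopropane is too poor an acceptor for chloride opening, and the unselectively formed C1 centre is erased in step 14.

Step 5
Reactants: 7 ene alcohol; 8 ethylmagnesium bromide
Product: 9 1-{(1S,2S)-2-[3-(hydroxymethyl)-4-methylpent-4-en-1-yl]-2-methylcyclopropyl}propan-1-one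
Conditions: EtMgBr (3 equiv), THF, 0 °C; aq NH4Cl
Reagents that add atoms: none
Why: Weinreb ketone synthesis, in which the first equivalent only deprotonates the alcohol and the chelated tetrahedral adduct stops the addition at the ethyl ketone that supplies C8 and its methyl group.

Step 6
Reactants: 9 hydroxy ethyl ketone; 10 SAMP, (S)-1-amino-2-(methoxymethyl)pyrrolidine
Product: 11 SAMP hydrazone of 9
Conditions: 4 Å MS, cyclohexane, reflux
Reagents that add atoms: none
Why: Hydrazone condensation driven by removal of water installs the auxiliary for step 12 and leaves the primary alcohol, the isopropenyl group and the cyclopropane untouched.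

Step 7
Reactants: 12 (S)-epichlorohydrin; 13 trimethylsilylacetylene
Product: 14 (S)-1-chloro-5-(trimethylsilyl)pent-4-yn-2-ol
Conditions: n-BuLi, THF, −78 °C; BF3·OEt2; then 12, −78 °C
Reagents that add atoms: none
Why: BF3-assisted epoxide opening by a lithium acetylide (Yamaguchi–Hirao alkynylation) occurs at the unsubstituted epoxide carbon (future C5) faster than chloride displacement, so the C–O bond of the stereocentre is not touched and C6 is taken unchanged from 12.

Step 8
Reactants: 14 chlorohydrin
Product: 15 (S)-{[1-chloro-5-(trimethylsilyl)pent-4-yn-2-yl]oxy}triethylsilane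
Conditions: TESCl, imidazole, CH2Cl2, 0 °C → rt
Reagents that add atoms: chlorotriethylsilane, CC[Si](Cl)(CC)CC
Why: Standard silylation blocks epoxide re-closure in the basic step 9 and installs the only protecting group of the route, which is later used up productively in step 17.

Step 9
Reactants: 15 silyl ether
Product: 16 (S)-[(1-chloropent-4-yn-2-yl)oxy]triethylsilane
Conditions: K2CO3 (0.3 equiv), MeOH, 0 °C
Reagents that add atoms: none
Why: Base-catalysed methanolysis cleaves the C(sp)–Si bond much faster than a secondary triethylsilyl ether and frees the terminal alkyne.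

Step 10
Reactants: 16 terminal alkyne; 17 trimethylaluminium
Product: 19 (S,E)-[(1-chloro-5-iodo-4-methylpent-4-en-2-yl)oxy]triethylsilane, via vinylalane 18 (not isolated)
Conditions: Me3Al (3 equiv), Cp2ZrCl2 (0.25 equiv), CH2Cl2, 0 °C → rt; then I2, THF, −30 °C
Reagents that add atoms: iodine, II
Why: Negishi zirconium-catalysed carboalumination adds methyl to the internal and aluminium to the terminal alkyne carbon in a syn fashion, and iodinolysis with retention gives the E vinyl iodide (C5 trans to iodine) that fixes the C3=C4 geometry.

Step 11
Reactants: 19 chloride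
Product: 20 (S,E)-[(1,5-diiodo-4-methylpent-4-en-2-yl)oxy]triethylsilane
Conditions: NaI (5 equiv), NaHCO3 (trace), 2-butanone, reflux
Reagents that add atoms: sodium iodide, [Na+].[I-]
Why: Finkelstein exchange driven by precipitation of sodium chloride converts the sluggish primary chloride into the iodide needed for alkylation, and the vinyl iodide and silyl ether are inert under neutral conditions.

Step 12
Reactants: 11 SAMP hydrazone; 20 diiodide
Product: 22 alkylated SAMP hydrazone (6R,8S,10S,12S), via dilithiated azaenolate 21 (not isolated)
Conditions: LDA (2.2 equiv), THF, 0 °C; −100 °C, add 20; → −20 °C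
Reagents that add atoms: none
Why: Enders SAMP-hydrazone alkylation, in which LDA removes the O–H and then a proton of the ethyl CH2 (the cyclopropyl C10–H is not acidic), the chelated azaenolate is alkylated by the primary iodide on the face left open by the methoxymethylpyrrolidine, which with SAMP gives 8S as for simple ethyl ketones, and the lithium alkoxide and the vinyl iodide are spectators at low temperature (C6 is spatially unchanged and reads R only because CIP priorities change).

Step 13
Reactants: 22 alkylated hydrazone
Product: 23 hydroxy ketone (6R,8S,10S,12S) with C6 OTES and E vinyl iodide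
Conditions: CuCl2·2H2O (3 equiv), THF/pH 7 phosphate buffer, 0 °C → rt; aq NH3/NH4Cl wash
Reagents that add atoms: water, O
Why: Copper(II)-assisted hydrazone hydrolysis at neutral pH is driven by binding of the released hydrazine, is known to spare α-stereocentres, and avoids both ozone (alkenes present) and strong acid (silyl ether present).

Step 14
Reactants: 23 hydroxy ketone
Product: 25 keto enal bearing the C1 isopropylidene group, via isopropenyl aldehyde 24 (not isolated)
Conditions: Dess–Martin periodinane, NaHCO3, CH2Cl2, 0 °C → rt; then Et3N (0.5 equiv), CH2Cl2, rt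
Reagents that add atoms: none
Why: Dess–Martin oxidation followed by amine-catalysed migration of the β,γ double bond into conjugation gives the tetrasubstituted enal, removes the C1 stereocentre, and uses a base too weak to enolise the C9 ketone and endanger C8.

Step 15
Reactants: 25 keto enal vinyl iodide
Product: 26 cyclopropane-fused 13-membered dienol (both C2 epimers) with C6 OTES
Conditions: CrCl2 (10 equiv), NiCl2 (0.1 equiv), DMSO/THF 3:1, 2 mM, slow addition, rt
Reagents that add atoms: none
Why: Nozaki–Hiyama–Kishi macrocyclisation forms C2–C3, since the alkenylchromium species made with retention of the E geometry adds 1,2 to the aldehyde and ignores the C9 ketone, high dilution favours ring closure, and the C2 configuration is irrelevant.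

Step 16
Reactants: 26 macrocyclic dienol
Product: 27 C6 O-triethylsilyl ether of the (6R,8S,10S,12S) hydroxy diketone: 13-membered carbocycle fused to the C10–C11–C12 cyclopropane
Conditions: Dess–Martin periodinane, NaHCO3, CH2Cl2, 0 °C
Reagents that add atoms: none
Why: Buffered Dess–Martin oxidation converts both epimers of the acid-sensitive bis-allylic alcohol into one cross-conjugated dienone without allylic transposition.

Step 17
Reactants: 27 silyl-protected macrocyclic precursor; 28 trimethylsilyl acetate
Product: 31 (6R,8S,12R,9Z)-3,4-deoxy target: 14-membered dienone bearing the Z alkylidene oxolane plus the C12 acetate, via bicyclic silyl ketal 29 (not isolated), via oxocarbenium triflate 30 (not isolated)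
Conditions: TMSOAc (5 equiv), TMSOTf (0.3 equiv), 2,6-di-tert-butyl-4-methylpyridine (0.5 equiv), CH2Cl2 (0.01 M), −78 → −30 °C; Et3N quench at low temperature, aq NaHCO3
Reagents that add atoms: none
Why: Proposed new method: TMSOTf silylates the C9 ketone, the C6 silyl ether oxygen adds to it and passes its Et3Si group on to triflate to give silyl ketal 29, loss of Et3SiOSiMe3 leaves the cyclopropyl-substituted oxocarbenium ion 30 (so far the course of a Noyori ketalisation), and TMSOAc then attacks C12 from the rear of the C10–C12 bond, whose electrons become the C9=C10 π bond, while Me3Si returns to triflate. The closest known reaction types are the stereoinvertive opening of cyclopropyl ketones and cyclopropylcarbinyl cations at a quaternary carbon by silyl halides or azides, the acid acetolysis of cyclopropyl ketones, the Julia homoallyl rearrangement and the capture of Prins cations by TMSOAc; untested is a ketal-derived oxocarbenium ion as trigger in combination with acetate. The oxolane closes in the 5-exo-trig mode (O6 onto C9), and the 14-membered carbocycle is not closed by cyclisation but arises when the bond shared by the three- and 13-membered rings breaks. C12 should become R by inversion of the S centre set in step 1, because the oxygen-stabilised cation holds little charge at C12 and opens only under nucleophilic push, and the Z geometry should follow from the bisected conformer that keeps the three-membered ring next to the ring oxygen and C10–H next to C8 and its methyl group. The step needs attack at C12 and not at C11 or C9, which the tertiary against primary carbon and the reversibility of acetate addition at C9 secure, and it needs the exocyclic alkene, which is secured because the double bond is made from a σ bond and not by loss of a proton, the hindered pyridine removing any adventitious acid that could move it to C8=C9 or epimerise C8. The silyl ether together with TMSOAc is preferred to the free alcohol together with Ac2O because O6 cannot be acylated irreversibly and no acetic acid is formed, and the dienone should stay passive because its two fully substituted β-carbons block the U-shaped conformer that a Nazarov closure requires.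

Step 18
Reactants: 31 3,4-deoxy target
Product: 32 target CNP0162736.1, (3R,4S,6R,8S,12R,9Z)
Conditions: La(Oi-Pr)3, (S)-BINOL, Ph3As=O (20 mol % each), TBHP (decane, 2 equiv), 4 Å MS, THF, rt
Reagents that add atoms: tert-butyl hydroperoxide, CC(C)(C)OO
Why: Catalytic asymmetric Weitz–Scheffer (nucleophilic) epoxidation, in which the lanthanum-bound peroxide adds to C4 and closes on C3 with the E relationship kept, the (S)-BINOL complex being the one expected from simple E-enones to give the αR, hence (3R,4S), epoxide, while the twisted tetrasubstituted C1 isopropylidene enone is too hindered and a nucleophilic oxidant in a non-acidic medium leaves the electron-rich enol ether and the tertiary acetate alone.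

Compound list
1 | geraniol | CC(C)=CCC/C(C)=C/CO | starting material
2 | diiodomethane | ICI | starting material
3 | [(1S,2S)-2-methyl-2-(4-methylpent-3-en-1-yl)cyclopropyl]methanol | C[C@]1(CCC=C(C)C)C[C@@H]1CO | intermediate
4 | (1S,2S)-2-methyl-2-(4-methylpent-3-en-1-yl)cyclopropane-1-carboxylic acid | C[C@]1(CCC=C(C)C)C[C@@H]1C(=O)O | intermediate
5 | Weinreb amide of 4 | C[C@]1(CCC=C(C)C)C[C@@H]1C(=O)N(C)OC | intermediate
6 | formaldehyde (as paraformaldehyde) | C=O | starting material
7 | ene alcohol, Weinreb amide (C1 epimers) | C[C@]1(CCC(CO)C(C)=C)C[C@@H]1C(=O)N(C)OC | intermediate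
8 | ethylmagnesium bromide | CC[Mg]Br | starting material
9 | hydroxy ethyl ketone (C1 epimers) | C[C@]1(CCC(CO)C(C)=C)C[C@@H]1C(=O)CC | intermediate
10 | SAMP, (S)-1-amino-2-(methoxymethyl)pyrrolidine | COC[C@@H]1CCCN1N | starting material
11 | SAMP hydrazone of 9 | C[C@]1(CCC(CO)C(C)=C)C[C@@H]1C(CC)=NN2CCC[C@H]2COC | intermediate
12 | (S)-epichlorohydrin | ClC[C@@H]1CO1 | starting material
13 | trimethylsilylacetylene | C#C[Si](C)(C)C | starting material
14 | (S)-1-chloro-5-(trimethylsilyl)pent-4-yn-2-ol | ClC[C@@H](O)CC#C[Si](C)(C)C | intermediate
15 | triethylsilyl ether of 14 | ClC[C@@H](O[Si](CC)(CC)CC)CC#C[Si](C)(C)C | intermediate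
16 | (S)-[(1-chloropent-4-yn-2-yl)oxy]triethylsilane | ClC[C@@H](O[Si](CC)(CC)CC)CC#C | intermediate
17 | trimethylaluminium | C[Al](C)C | starting material
18 | (E)-vinylalane from 16 (not isolated) | ClC[C@@H](O[Si](CC)(CC)CC)C/C(C)=C/[Al](C)C | intermediate
19 | (S,E)-[(1-chloro-5-iodo-4-methylpent-4-en-2-yl)oxy]triethylsilane | ClC[C@@H](O[Si](CC)(CC)CC)C/C(C)=C/I | intermediate
20 | (S,E)-[(1,5-diiodo-4-methylpent-4-en-2-yl)oxy]triethylsilane | IC[C@@H](O[Si](CC)(CC)CC)C/C(C)=C/I | intermediate
21 | dilithiated azaenolate of 11 (not isolated) | C[C@]1(CCC(CO[Li])C(C)=C)C[C@@H]1C(=CC)N([Li])N2CCC[C@H]2COC | intermediate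
22 | alkylated SAMP hydrazone (6R,8S,10S,12S) | C[C@]1(CCC(CO)C(C)=C)C[C@@H]1C(=NN2CCC[C@H]2COC)[C@@H](C)C[C@@H](O[Si](CC)(CC)CC)C/C(C)=C/I | intermediate
23 | hydroxy ketone, C6 OTES, vinyl iodide | C[C@]1(CCC(CO)C(C)=C)C[C@@H]1C(=O)[C@@H](C)C[C@@H](O[Si](CC)(CC)CC)C/C(C)=C/I | intermediate
24 | isopropenyl (β,γ-unsaturated) aldehyde (not isolated) | C[C@]1(CCC(C=O)C(C)=C)C[C@@H]1C(=O)[C@@H](C)C[C@@H](O[Si](CC)(CC)CC)C/C(C)=C/I | intermediate
25 | isopropylidene keto enal | C[C@]1(CCC(C=O)=C(C)C)C[C@@H]1C(=O)[C@@H](C)C[C@@H](O[Si](CC)(CC)CC)C/C(C)=C/I | intermediate
26 | cyclopropane-fused 13-membered dienol (C2 epimers), C6 OTES | C[C@]12C[C@@H]1C(=O)[C@@H](C)C[C@@H](O[Si](CC)(CC)CC)C/C(C)=C/C(O)C(=C(C)C)CC2 | intermediate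
27 | key-step precursor: C6 OTES ether of the cyclopropane-fused 13-membered hydroxy diketone | C[C@]12C[C@@H]1C(=O)[C@@H](C)C[C@@H](O[Si](CC)(CC)CC)C/C(C)=C/C(=O)C(=C(C)C)CC2 | intermediate
28 | trimethylsilyl acetate | CC(=O)O[Si](C)(C)C | starting material
29 | bicyclic C9 trimethylsilyl ketal (not isolated) | C[C@]12C[C@@H]1C3(O[Si](C)(C)C)O[C@H](C[C@@H]3C)C/C(C)=C/C(=O)C(=C(C)C)CC2 | intermediate
30 | C9 oxocarbenium triflate (not isolated) | C[C@]12C[C@@H]1C3=[O+][C@H](C[C@@H]3C)C/C(C)=C/C(=O)C(=C(C)C)CC2.[O-]S(=O)(=O)C(F)(F)F | intermediate
31 | 3,4-deoxy target (Z enol ether, C12 acetate, dienone) | CC(=O)O[C@@]1(C)C/C=C2\O[C@H](C[C@@H]2C)C/C(C)=C/C(=O)C(=C(C)C)CC1 | intermediate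
32 | CNP0162736.1 | CC(=O)O[C@@]1(C)C/C=C2\O[C@H](C[C@@H]2C)C[C@]2(C)O[C@H]2C(=O)C(=C(C)C)CC1 | target

Total step count: 18. Longest linear sequence: 13 steps (steps 1–6 and 12–18). The side branch, steps 7–11, joins at step 12.

Steps most likely to fail

Step 17 carries the new-method label.
- What may go wrong: the cation may lose a proton, at C8 or around C12 once the ring opens, faster than acetate arrives.
- A loose ion pair may erode the configuration at C12.
- Acetate may open the silylated ketone before O6 has closed.
- The fallback runs from 27 back to 31, separates the events and uses known reactions only.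
- Buffered fluoride (HF·pyridine, pyridine, THF, 0 °C) frees the C6-hydroxy diketone F1.
- Brønsted-acid acetolysis of the cyclopropyl ketone follows (AcOH, cat. TsOH, rt). This is the classical homoconjugate addition, which places acetate on the more substituted carbon anti to the breaking bond, and it gives the ring-expanded 14-membered γ-acetoxy hydroxy diketone F2.
- Premature opening in step 17 would, after desilylation, lead to the same compound.
- HC(OMe)3, MeOH and PPTS close F2 to the bicyclic methyl ketal F3.
- Silyl triflate/amine elimination of the ketal (TMSOTf, i-Pr2NEt, CH2Cl2, −20 °C) removes methanol towards the less substituted side, C10. Allylic strain against the C8 methyl group favours the Z isomer, and the product is 31.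

Step 18.
- What may go wrong: conjugate addition to the β,β-disubstituted C4 may be slow, or the macrocycle may override the catalyst and give poor facial selectivity.
- The fallback runs from 31 to 32 and replaces nucleophilic epoxidation by hydroxyl-directed, reagent-controlled epoxidation.
- Corey–Bakshi–Shibata 1,2-reduction uses the (R)-oxazaborolidine and catecholborane (toluene, −78 °C), with the α-branched C1 alkenyl group acting as the large substituent. It gives the (2S)-dienol F4.
- Sharpless epoxidation follows (diethyl tartrate as the enantiomer chosen for the epoxide configuration of F5, Ti(Oi-Pr)4, TBHP, 4 Å MS, CH2Cl2, −20 °C). Oxygen is delivered to the required face of C3=C4 and gives the epoxy alcohol F5.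
- Buffered Dess–Martin oxidation of F5 gives 32.

Step 12.
- What may go wrong: substitution at a β-branched, β-oxygenated primary iodide may be so slow that elimination or proton transfer wins, and selectivity may erode on warming.
- The fallback sets out from 19 and from azaenolate 21 (made from 11 as in step 12), returns at 22, and exchanges halide displacement for strain-driven epoxide opening.
- TBAF (THF, 0 °C) removes the silyl group of 19, and the liberated alkoxide displaces chloride to give (S,E)-2-(3-iodo-2-methylallyl)oxirane F6.
- Azaenolate 21 opens F6 at its CH2 terminus (metalated hydrazone/oxirane opening, −78 → 0 °C) to give the diol hydrazone F7. The sense of induction at C8 would have to be verified at this stage.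
- TESCl and imidazole give the bis-silyl ether F8.
- PPTS in MeOH at 0 °C frees only the primary alcohol, which gives 22.

Further compounds
F1 | step 17 | C6-hydroxy diketone, cyclopropane-fused 13-membered ring (6R,8S,10S,12S) | C[C@]12C[C@@H]1C(=O)[C@@H](C)C[C@@H](O)C/C(C)=C/C(=O)C(=C(C)C)CC2
F2 | step 17 | ring-expanded 14-membered 12-acetoxy-6-hydroxy-2,9-diketone (6R,8S,12R) | CC(=O)O[C@@]1(C)CCC(=O)[C@@H](C)C[C@@H](O)C/C(C)=C/C(=O)C(=C(C)C)CC1
F3 | step 17 | bicyclic C9 methyl ketal of F2 | CC(=O)O[C@@]1(C)CCC2(OC)O[C@H](C[C@@H]2C)C/C(C)=C/C(=O)C(=C(C)C)CC1
F4 | step 18 | (2S)-dienol from 31 | CC(=O)O[C@@]1(C)C/C=C2\O[C@H](C[C@@H]2C)C/C(C)=C/[C@H](O)C(=C(C)C)CC1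
F5 | step 18 | (2R,3S,4S)-epoxy alcohol | CC(=O)O[C@@]1(C)C/C=C2\O[C@H](C[C@@H]2C)C[C@]2(C)O[C@H]2[C@H](O)C(=C(C)C)CC1
F6 | step 12 | (S,E)-2-(3-iodo-2-methylallyl)oxirane | C1O[C@H]1C/C(C)=C/I
F7 | step 12 | diol SAMP hydrazone (free C2 and C6 hydroxyls) | C[C@]1(CCC(CO)C(C)=C)C[C@@H]1C(=NN2CCC[C@H]2COC)[C@@H](C)C[C@@H](O)C/C(C)=C/I
F8 | step 12 | bis(triethylsilyl) ether of F7 | C[C@]1(CCC(CO[Si](CC)(CC)CC)C(C)=C)C[C@@H]1C(=NN2CCC[C@H]2COC)[C@@H](C)C[C@@H](O[Si](CC)(CC)CC)C/C(C)=C/I
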